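(The data are calculated for an exercise; scatter was added.)

| setting | south-east | west | south | flask |
|---|---|---|---|---|
| substrate | 15 mM (fed, over 4.0 min) | 24 mM (fed, over 4.0 min) | 11 mM (fed, over 4.0 min) | 11 mM (fed, over 4.0 min) |
| first nucleophile | 11 mM | 11 mM | 5.5 mM | 11.0 mM |
| second nucleophile | 6.6 mM | 6.6 mM | 6.6 mM | 6.60 mM |
| remark | run made earlier; the fed solution adds 0.50 times the starting volume | run made earlier; the fed solution adds 0.50 times the starting volume | run made earlier; the fed solution adds 0.50 times the starting volume | the fed solution adds 0.50 times the starting volume |
| time |  |  |  | 5.0 h |

| run | time / h | solvolysis product / % | other capture product / % |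
|---|---|---|---|
| south-east | 0.417 | 66.9 | 29.7 |
| south-east | 1.00 | 69.8 | 30.1 |
| south-east | 2.00 | 69.6 | 29.3 |
| south-east | 5.00 | 69.2 | 29.8 |
| west | 0.667 | 76.6 | 24.5 |
| west | 2.00 | 76.2 | 24.4 |
| west | 3.00 | 76.2 | 24.1 |
| west | 5.00 | 76.2 | 23.4 |
| south | 0.417 | 63.8 | 33.1 |
| south | 1.00 | 66.5 | 34.2 |
| south | 2.00 | 66.8 | 33.6 |
| south | 5.00 | 66.1 | 33.5 |

(each reading ± 0.5 percentage points)

- charges are per starting volume, the dose included; the dosed solution carries all of it
- what was read earlier has a scatter of 0.5 percentage points, one standard deviation

* solvolysis product at 5.0 h, in percent of the substrate charged
* other capture product at 5.0 h, in percent of the substrate charged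

The easy step was to add the two products of the south run: they came to 96.9 % of the substrate charged at 0.417 h and 99.6 % at 5.00 h. From this I took it that the first nucleophile holds material briefly and gives it back, and that one intermediate finally goes either to solvent or to the second nucleophile, which is consumed as it captures. If capture goes with c(second nucleophile) and solvolysis does not, then, with amounts per starting volume, c(solvolysis product) = K ln(starting c(second nucleophile) / final c(second nucleophile)). The south-east run, with 4.47 mM of other capture product at 5.00 h, gave 9.18 mM for K, the crossing amount, which is the amount of second nucleophile per starting volume at which capture and solvolysis go equally fast, a selectivity factor written as an amount.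

The flask looks nearly the same as the south run: both take 11 mM of substrate and 6.60 mM of second nucleophile, which stands below the crossing amount. The south run had half the first nucleophile, yet its 3.68 mM of other capture product read as a crossing amount of 8.90 mM, close to the south-east value. So I expected the two flasks to end together. Solving the balance for the flask with the south-east value, I reckoned 3.64 mM of other capture product, which is 33.1 %, leaving 66.9 % as solvolysis product. The forecast gave 66.7 % and 33.1 %, on the ground that “halving the first nucleophile has no visible effect”; its solvolysis figure stood 0.20 percentage points below mine.

The flask gave 66.4 % of solvolysis product and 33.6 % of other capture product at 5.0 h.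

    substrate → intermediate (k = 0.00250 s⁻¹)
    first nucleophile + intermediate ⇌ target (K = 68.0 L mol⁻¹, k = 560 L mol⁻¹ s⁻¹)
    second nucleophile + intermediate → other capture product (k = 1800 L mol⁻¹ s⁻¹)
    intermediate → solvolysis product (k = 11.0 s⁻¹)

These amounts make the crossing amount of the flask 8.91 mM, close to the value I carried. A neighbouring flask, like this one in all but its second nucleophile, starts with 11 mM of it, which is above the crossing amount, whereas the flask started below it. The same balance with the south-east value gives about 47.0 % of other capture product for it. That neighbour gave 47.6 % of other capture product and 52.4 % of solvolysis product, with 52 % of its second nucleophile left.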